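**Plan**

1. Atoms are numbered C1–C28 in heavy-atom order of the target SMILES. The last cut removes the four C–O bonds of the oxiranes C9–O10–C11 and C20–O21–C22. Each oxirane lies trans to the neighbouring carbinol oxygen (O13 on C12, O19 on C18) and beside a carbonyl (C7, C23) that can travel as a ketal; C9=C11 and C20=C22 are the only exposed alkenes of the two carbocycles, because C5=C6 and C16=C17 are tetrasubstituted and buried in the cage, so a silyl ether on O13/O19 can steer an epoxidation.
2. The two cyclohexadiene rings are traced back to 4-methoxyphenol rings (OMe on C7/C23, OH on C12/C18): oxidative dearomatisation gives the quinone monoketals, and a CBS reduction sets C12/C18.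
3. The aromatic cage is cut at C4–C5/C4–O3 and C25–C17/C25–O26 (twofold oxa-Pictet–Spengler closure around a glyoxal bis-acetal that supplies C4–C25), leaving an all-syn, C2-symmetric 3,4-diarylhexane-2,5-diol.
4. The diol is cut at C14–C15 (oxidative homocoupling of an arylacetyl oxazolidinone enolate) and at the C2/C27 carbinols (methyl ketones, CBS reduction).
5. Forward order: arylacetic acid → imide → C14–C15 bond → diketone → diol → both pyrans and the eight-membered ring in one operation → dearomatisation → carbinols → silyl ethers → oxiranes → unmasking.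
6. Stereochemistry: C14/C15 from the (S)-oxazolidinone, C2/C27 and C12/C18 from (S)-CBS reductions, C4/C25 from the geometric demands of the cage, C9/C11/C20/C22 from the silyl ethers.

Key step: step 15

Remark: a 4-silyloxycyclohexa-2,5-dienone that still carries H on C12/C18 is the keto tautomer of a hydroquinone monosilyl ether and would aromatise with base; C7/C23 are therefore kept as dimethyl ketals through the epoxidation and a neutral oxygen-transfer reagent is used.

Assumption: the enolate dimerisation forms each new bond on the face away from the isopropyl group of the chelated Z-enolate (the usual facial sense of this auxiliary), which for an arylacetyl imide of the (S)-auxiliary corresponds to the (2S,3S) dimer.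

**Route**

Step 1
Reactants: 1 4-(benzyloxy)phenol
Product: 2 4-(benzyloxy)-2-bromophenol
Conditions: NBS (1.0 equiv), CH2Cl2, 0 °C
Reagents that add atoms: N-bromosuccinimide, O=C1CCC(=O)N1Br
Why: Electrophilic aromatic bromination in which the free hydroxyl is the stronger ortho/para director and its para position is blocked, so bromine should enter ortho to OH.

Step 2
Reactants: 2 4-(benzyloxy)-2-bromophenol
Product: 3 4-(benzyloxy)-2-bromo-1-methoxybenzene
Conditions: MeI, K2CO3, acetone, reflux
Reagents that add atoms: iodomethane, CI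
Why: Williamson ether synthesis on the phenoxide, which fixes the methyl ether that later becomes the C7/C23 ketal.

Step 3
Reactants: 3 4-(benzyloxy)-2-bromo-1-methoxybenzene
Product: 4 ethyl 2-[5-(benzyloxy)-2-methoxyphenyl]acetate
Conditions: BrZnCH2CO2Et (1.5 equiv), Pd(dba)2 (2 mol %), Q-Phos (2 mol %), THF, 50 °C
Reagents that add atoms: (2-ethoxy-2-oxoethyl)zinc bromide, CCOC(=O)C[Zn]Br
Why: Palladium-catalysed cross-coupling of a Reformatsky reagent with an aryl bromide (Negishi-type ester α-arylation), which should tolerate the electron-rich ortho-methoxy arene and the benzyl ether.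

Step 4
Reactants: 4 ethyl 2-[5-(benzyloxy)-2-methoxyphenyl]acetate
Product: 5 2-[5-(benzyloxy)-2-methoxyphenyl]acetic acid
Conditions: LiOH·H2O, THF/MeOH/H2O, rt; then 1 M HCl
Reagents that add atoms: lithium hydroxide, [Li+].[OH-]
Why: Ester saponification, with no stereocentre or sensitive group at risk.

Step 5
Reactants: 5 2-[5-(benzyloxy)-2-methoxyphenyl]acetic acid; 6 (S)-4-isopropyloxazolidin-2-one
Product: 8 (S)-3-{2-[5-(benzyloxy)-2-methoxyphenyl]acetyl}-4-isopropyloxazolidin-2-one, via pivalic mixed anhydride 7 (not isolated)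
Conditions: PivCl, Et3N, THF, −20 °C; then LiCl, 6, −20 °C → rt
Reagents that add atoms: none
Why: N-acylation of the oxazolidinone by a mixed pivalic anhydride (LiCl/Et3N protocol), in which the auxiliary should attack the unhindered arylacetyl carbonyl.

Step 6
Reactants: 8 (S)-3-{2-[5-(benzyloxy)-2-methoxyphenyl]acetyl}-4-isopropyloxazolidin-2-one (two molecules)
Product: 10 (2S,3S)-2,3-bis[5-(benzyloxy)-2-methoxyphenyl]-1,4-bis[(S)-4-isopropyl-2-oxooxazolidin-3-yl]butane-1,4-dione, via lithium Z-enolate 9 (not isolated)
Conditions: LDA (1.1 equiv), THF, −78 °C; then TiCl4 (1.1 equiv), −78 → 0 °C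
Reagents that add atoms: none
Why: Oxidative homocoupling of an imide enolate (titanium(IV) enolate, homolysis to the α-acyl benzylic radical, dimerisation), in which each centre should bond on the face away from the isopropyl group and so give the C2-symmetric (2S,3S) dimer that becomes C14/C15.

Step 7
Reactants: 10 (2S,3S)-bis-imide
Product: 11 S,S′-diethyl (2S,3S)-2,3-bis[5-(benzyloxy)-2-methoxyphenyl]butanebis(thioate)
Conditions: EtSH, n-BuLi, THF, 0 °C
Reagents that add atoms: lithium ethanethiolate (from ethanethiol and n-butyllithium), [Li+].CC[S-]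
Why: Thiolate cleavage of the N-acyl oxazolidinone at the exocyclic carbonyl (acyl substitution), by a weakly basic nucleophile that should leave the acidic benzylic α-centres untouched.

Step 8
Reactants: 11 bis(S-ethyl thioester)
Product: 12 (3S,4S)-3,4-bis[5-(benzyloxy)-2-methoxyphenyl]hexane-2,5-dione
Conditions: Me2CuLi (from CuI and MeLi, 3 equiv per thioester), Et2O, −78 → −30 °C; aq NH4Cl
Reagents that add atoms: lithium dimethylcuprate, [Li+].C[Cu-]C
Why: Ketone synthesis from a thioester and a lithium dialkylcuprate, which should stop at the ketone and is too weakly basic to enolise the α-aryl centres.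

Step 9
Reactants: 12 (3S,4S)-diketone
Product: 13 (2R,3S,4S,5R)-3,4-bis[5-(benzyloxy)-2-methoxyphenyl]hexane-2,5-diol
Conditions: (S)-Me-CBS (0.4 equiv), BH3·SMe2, THF, −20 °C; then MeOH
Reagents that add atoms: none
Why: CBS reduction of methyl ketones with a branched α-substituent, in which the (S)-catalyst should give the (R)-carbinols at C2/C27, in line with the Felkin–Anh preference (aryl anti to hydride) for the 2,3-syn relationship.

Step 10
Reactants: 13 (2R,3S,4S,5R)-diol; 14 1,1,2,2-tetramethoxyethane
Product: 16 bis(benzyl ether) of the aromatic cage (2R,4S,14S,15S,25S,27R; two 3-methylisochromans joined C4–C25 and C14–C15, OMe on C7/C23, OBn on C12/C18), via mono-isochroman dimethyl acetal 15 (not isolated)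
Conditions: 14 (1.1 equiv), BF3·OEt2 (4 equiv), CH2Cl2 (0.01 M), 0 °C → rt
Reagents that add atoms: none
Why: Proposed new method: a twofold oxa-Pictet–Spengler cyclisation around one glyoxal bis-acetal, in which BF3 ionises one acetal carbon (C4), O3 captures it and the O3=C4 oxocarbenium ion is attacked by C5 (the only free ring position next to the side chain, since C7 carries OMe, and activated by the ortho benzyloxy group) to give 15, after which the second acetal carbon (C25) engages O26 and C17 in the same way (in either order) and thereby closes the second pyran and the eight-membered carbocycle; the closest known reaction type is the BF3-mediated oxa-Pictet–Spengler synthesis of 5,8-dialkoxy-1,3-dimethylisochromans from 1-(2,5-dialkoxyphenyl)propan-2-ols and acetaldehyde dimethyl acetal; C4 and C25 are set by the cage, because only the isomer with C25 cis to C15 on the first pyran can close, an arrangement favoured by the peri alkoxy groups (C7–OMe, C12–OBn) that push one of the C4/C14 substituents axial, and a wrong C4 epimer can re-ionise at the o-alkoxybenzylic C4–O3 bond.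

Step 11
Reactants: 16 bis(benzyl ether) cage
Product: 17 bis-phenol cage (OH on C12/C18, OMe on C7/C23)
Conditions: H2 (1 atm), 10% Pd/C, EtOAc/MeOH, rt
Reagents that add atoms: none
Why: Hydrogenolysis of aryl benzyl ethers, which should be much faster than cleavage of the hindered secondary benzylic C4–O3/C25–O26 ring ethers.

Step 12
Reactants: 17 bis-phenol cage
Product: 18 bis(quinone monoketal) cage (C12/C18 ketones, C7/C23 dimethyl ketals)
Conditions: PhI(OAc)2 (2.2 equiv), MeOH, 0 °C
Reagents that add atoms: methanol, CO
Why: Hypervalent-iodine oxidative dearomatisation of a 4-methoxyphenol in methanol, which should deliver the para-quinone monoketal with the ketone at the former phenol carbon.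

Step 13
Reactants: 18 bis(quinone monoketal) cage
Product: 19 (12R,18R)-bis(dienol) cage (C7/C23 dimethyl ketals)
Conditions: (S)-Me-CBS (1.0 equiv), BH3·SMe2, toluene, −40 °C; MeOH, then aq NaHCO3
Reagents that add atoms: none
Why: CBS 1,2-reduction of a cross-conjugated dienone in which the fully substituted C5 (C17) side acts as the large group and the CH=CH side as the small one, so the (S)-catalyst should give the (12R,18R) carbinols with the hydroxyl on the ring face turned toward the other half of the cage.

Step 14
Reactants: 19 (12R,18R)-bis(dienol) cage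
Product: 20 (12R,18R)-bis(triethylsilyl ether) of the bis(dienol) cage
Conditions: TESCl, imidazole, DMAP (cat.), CH2Cl2, 0 °C
Reagents that add atoms: chlorotriethylsilane, CC[Si](Cl)(CC)CC
Why: Silylation of a secondary alcohol under basic conditions, which also guards the acid-labile bis-allylic carbinol against ionisation and installs the directing group.

Step 15
Reactants: 20 (12R,18R)-bis(triethylsilyl ether)
Product: 22 bis-epoxide (9R,11S,12S,18S,20S,22R) as its bis(triethylsilyl ether) and bis(dimethyl ketal), via mono-epoxide 21 (not isolated)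
Conditions: DMDO (acetone solution, 5 equiv), CH2Cl2, 0 °C → rt
Reagents that add atoms: dimethyldioxirane, CC1(C)OO1
Why: Dimethyldioxirane transfers an oxygen atom through a concerted spiro transition state to the cis-disubstituted C9=C11 and C20=C22 bonds, so both C–O bonds of each oxirane form at once (concerted [2+1] closure of each three-membered ring), first giving 21 and then 22. The closest known reaction type is the anti-selective peracid or dioxirane epoxidation of cyclohexenyl silyl ethers and enone ketals. C9/C11 are controlled by the C12 silyloxy group and C20/C22 by the C18 one: each bulky silyl ether occupies the ring face turned into the cleft toward the other half of the cage, so the oxidant should approach from the open outer face, anti to the silyloxy group. The step needs site selectivity for the disubstituted over the tetrasubstituted alkenes; this is secured because C5=C6 and C16=C17 carry four branched oxygenated substituents and are screened on one face by the methyl-bearing O–CH(CH3) bridge and on the other by the second half of the cage. Keeping C7/C23 as dimethyl ketals removes the aromatisation channel of a free dienone, and the neutral reagent should leave the bis-allylic ketals and silyl ethers intact.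

Step 16
Reactants: 22 bis-epoxide bis(triethylsilyl ether) bis(dimethyl ketal)
Product: 23 epoxytwinol A
Conditions: 48% aq HF, MeCN, 0 °C → rt
Reagents that add atoms: water, O
Why: Acid hydrolysis of the two allylic dimethyl ketals (via the C7/C23 oxocarbenium ions) with concurrent fluoride-assisted cleavage of the triethylsilyl ethers, under which the electron-poor oxiranes and all set stereocentres should persist.

**Compound list**

1 | 4-(benzyloxy)phenol | Oc1ccc(OCc2ccccc2)cc1 | starting material
2 | 4-(benzyloxy)-2-bromophenol | Oc1ccc(OCc2ccccc2)cc1Br | intermediate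
3 | 4-(benzyloxy)-2-bromo-1-methoxybenzene | COc1ccc(OCc2ccccc2)cc1Br | intermediate
4 | ethyl 2-[5-(benzyloxy)-2-methoxyphenyl]acetate | CCOC(=O)Cc1cc(OCc2ccccc2)ccc1OC | intermediate
5 | 2-[5-(benzyloxy)-2-methoxyphenyl]acetic acid | OC(=O)Cc1cc(OCc2ccccc2)ccc1OC | intermediate
6 | (S)-4-isopropyloxazolidin-2-one | CC(C)[C@H]1COC(=O)N1 | starting material
7 | 2-[5-(benzyloxy)-2-methoxyphenyl]acetic pivalic anhydride | CC(C)(C)C(=O)OC(=O)Cc1cc(OCc2ccccc2)ccc1OC | intermediate
8 | (S)-3-{2-[5-(benzyloxy)-2-methoxyphenyl]acetyl}-4-isopropyloxazolidin-2-one | COc1ccc(OCc2ccccc2)cc1CC(=O)N1[C@@H](C(C)C)COC1=O | intermediate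
9 | lithium (Z)-enolate of 8 | [Li+].COc1ccc(OCc2ccccc2)cc1/C=C(\[O-])N1[C@@H](C(C)C)COC1=O | intermediate
10 | (2S,3S)-2,3-bis[5-(benzyloxy)-2-methoxyphenyl]-1,4-bis[(S)-4-isopropyl-2-oxooxazolidin-3-yl]butane-1,4-dione | O=C([C@H](c1cc(OCc2ccccc2)ccc1OC)[C@@H](c1cc(OCc2ccccc2)ccc1OC)C(=O)N1[C@@H](C(C)C)COC1=O)N1[C@@H](C(C)C)COC1=O | intermediate
11 | S,S′-diethyl (2S,3S)-2,3-bis[5-(benzyloxy)-2-methoxyphenyl]butanebis(thioate) | CCSC(=O)[C@H](c1cc(OCc2ccccc2)ccc1OC)[C@@H](c1cc(OCc2ccccc2)ccc1OC)C(=O)SCC | intermediate
12 | (3S,4S)-3,4-bis[5-(benzyloxy)-2-methoxyphenyl]hexane-2,5-dione | CC(=O)[C@H](c1cc(OCc2ccccc2)ccc1OC)[C@@H](c1cc(OCc2ccccc2)ccc1OC)C(C)=O | intermediate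
13 | (2R,3S,4S,5R)-3,4-bis[5-(benzyloxy)-2-methoxyphenyl]hexane-2,5-diol | C[C@@H](O)[C@H](c1cc(OCc2ccccc2)ccc1OC)[C@@H](c1cc(OCc2ccccc2)ccc1OC)[C@@H](C)O | intermediate
14 | 1,1,2,2-tetramethoxyethane | COC(OC)C(OC)OC | starting material
15 | (1S,3R,4S)-8-(benzyloxy)-4-{(1S,2R)-1-[5-(benzyloxy)-2-methoxyphenyl]-2-hydroxypropyl}-1-(dimethoxymethyl)-5-methoxy-3-methylisochromane | C[C@H]1O[C@H](C(OC)OC)c2c(c(OC)ccc2OCc3ccccc3)[C@@H]1[C@@H](c1cc(OCc2ccccc2)ccc1OC)[C@@H](C)O | intermediate
16 | bis(benzyl ether) of the aromatic cage (2R,4S,14S,15S,25S,27R; OMe on C7/C23, OBn on C12/C18) | C[C@H]1O[C@H]2c3c(c(OC)ccc3OCc4ccccc4)[C@@H]1[C@H]1c3c(c(OCc4ccccc4)ccc3OC)[C@@H]2O[C@@H]1C | intermediate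
17 | bis-phenol aromatic cage (OH on C12/C18, OMe on C7/C23) | C[C@H]1O[C@H]2c3c(c(OC)ccc3O)[C@@H]1[C@H]1c3c(c(O)ccc3OC)[C@@H]2O[C@@H]1C | intermediate
18 | bis(quinone monoketal) cage (C12/C18 ketones, C7/C23 dimethyl ketals) | C[C@H]1O[C@H]2C3=C(C(OC)(OC)C=CC3=O)[C@@H]1[C@H]1C3=C(C(=O)C=CC3(OC)OC)[C@@H]2O[C@@H]1C | intermediate
19 | (12R,18R)-bis(dienol) cage (C7/C23 dimethyl ketals) | C[C@H]1O[C@H]2C3=C(C(OC)(OC)C=C[C@H]3O)[C@@H]1[C@H]1C3=C([C@H](O)C=CC3(OC)OC)[C@@H]2O[C@@H]1C | intermediate
20 | (12R,18R)-bis(triethylsilyl ether) of 19 | C[C@H]1O[C@H]2C3=C(C(OC)(OC)C=C[C@H]3O[Si](CC)(CC)CC)[C@@H]1[C@H]1C3=C([C@H](O[Si](CC)(CC)CC)C=CC3(OC)OC)[C@@H]2O[C@@H]1C | intermediate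
21 | mono-epoxide (C9–O10–C11 closed, C20=C22 intact) | C[C@H]1O[C@H]2C3=C(C(OC)(OC)[C@@H]4O[C@@H]4[C@H]3O[Si](CC)(CC)CC)[C@@H]1[C@H]1C3=C([C@H](O[Si](CC)(CC)CC)C=CC3(OC)OC)[C@@H]2O[C@@H]1C | intermediate
22 | bis(triethylsilyl ether) bis(dimethyl ketal) of epoxytwinol A | C[C@H]1O[C@H]2C3=C(C(OC)(OC)[C@@H]4O[C@@H]4[C@H]3O[Si](CC)(CC)CC)[C@@H]1[C@H]1C3=C([C@H](O[Si](CC)(CC)CC)[C@H]4O[C@H]4C3(OC)OC)[C@@H]2O[C@@H]1C | intermediate
23 | epoxytwinol A | C[C@H]1O[C@H]2C3=C(C(=O)[C@@H]4O[C@@H]4[C@H]3O)[C@@H]1[C@H]1C3=C([C@H](O)[C@H]4O[C@H]4C3=O)[C@@H]2O[C@@H]1C | target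

**Step count:** 16 steps in total; longest linear sequence 16 steps (from 1).

**Steps most likely to fail**

Step 10 (proposed new method). The first ring closure may place the acetal carbon trans to the C14 substituent, or the second oxocarbenium ion may be trapped intermolecularly, so that oligomeric acetals form and the cage never closes. The fallback sets out from diol 13 and separates the two closures with known reactions. An oxa-Pictet–Spengler reaction of 13 with ethyl glyoxylate (1 equiv, BF3·OEt2) should give the ethyl isochroman-1-carboxylate F1, whose C4 centre (α-aryl, α-alkoxy ester) can be equilibrated with DBU toward the isomer with the ester cis to the C14 substituent. Reduction with DIBAL-H at −78 °C should give the isochroman-1-carbaldehyde F2. An acid-mediated intramolecular oxa-Pictet–Spengler reaction of the aldehyde with O26 and C17 (TMSOTf, CH2Cl2, high dilution) then closes the second pyran, and the route is rejoined at cage 16.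

Step 15. Oxygen transfer may also reach the tetrasubstituted C5=C6/C16=C17 bonds, or the anti preference may erode on the nearly flat diene ring, giving mixtures of site- and face-isomeric epoxides. The fallback sets out from bis(quinone monoketal) 18 and moves the epoxidation in front of the carbonyl reduction. A Weitz–Scheffer epoxidation (t-BuOOH, DBU, CH2Cl2, 0 °C) of the C9=C11/C20=C22 enone bonds, now activated by the C12/C18 ketones and with no acidic ring C–H, should give the bis(epoxy ketone) F3 from the open outer face of the cage. DIBAL-H at −78 °C (hydride delivered on the oxirane face after coordination of aluminium to the oxirane oxygen) should give the trans bis(epoxy alcohol) F4. Hydrolysis of the ketals with aqueous HF in MeCN rejoins the route at 23.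

Step 6. Radical dimerisation of the hindered ortho-methoxyaryl enolate may proceed with poor facial control, or be diverted to α-chlorination and simple reprotonation. The fallback sets out from acid 5 and replaces auxiliary control by a classical resolution. Oxidation of the dianion of 5 (2 LDA, THF, then I2) is the known dl-selective route to 2,3-diarylsuccinic acids and should give the racemic dl-diacid F5. Crystallisation of its salt with a chiral amine (for example cinchonidine or cinchonine, whichever delivers the drawn enantiomer, or 1-phenylethylamine) should give the (2S,3S)-diacid F6. Steglich thioesterification (EtSH, DCC, DMAP) rejoins the route at bis-thioester 11.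

**Further compounds**

F1 | step 10 | ethyl (1S,3R,4S)-8-(benzyloxy)-4-{(1S,2R)-1-[5-(benzyloxy)-2-methoxyphenyl]-2-hydroxypropyl}-5-methoxy-3-methylisochromane-1-carboxylate | C[C@H]1O[C@H](C(=O)OCC)c2c(c(OC)ccc2OCc3ccccc3)[C@@H]1[C@@H](c1cc(OCc2ccccc2)ccc1OC)[C@@H](C)O
F2 | step 10 | corresponding isochromane-1-carbaldehyde (CHO on C4 in place of CO2Et) | C[C@H]1O[C@H](C=O)c2c(c(OC)ccc2OCc3ccccc3)[C@@H]1[C@@H](c1cc(OCc2ccccc2)ccc1OC)[C@@H](C)O
F3 | step 15 | bis(epoxy ketone) cage (oxiranes C9–O10–C11 and C20–O21–C22, C12/C18 ketones, C7/C23 dimethyl ketals) | C[C@H]1O[C@H]2C3=C(C(OC)(OC)[C@@H]4O[C@@H]4C3=O)[C@@H]1[C@H]1C3=C(C(=O)[C@H]4O[C@H]4C3(OC)OC)[C@@H]2O[C@@H]1C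
F4 | step 15 | bis(dimethyl ketal) of epoxytwinol A (free C12/C18 hydroxyls) | C[C@H]1O[C@H]2C3=C(C(OC)(OC)[C@@H]4O[C@@H]4[C@H]3O)[C@@H]1[C@H]1C3=C([C@H](O)[C@H]4O[C@H]4C3(OC)OC)[C@@H]2O[C@@H]1C
F5 | step 6 | rac-(2S*,3S*)-2,3-bis[5-(benzyloxy)-2-methoxyphenyl]succinic acid (dl racemate; the 2S,3S enantiomer is drawn) | OC(=O)[C@H](c1cc(OCc2ccccc2)ccc1OC)[C@@H](c1cc(OCc2ccccc2)ccc1OC)C(O)=O
F6 | step 6 | (2S,3S)-2,3-bis[5-(benzyloxy)-2-methoxyphenyl]succinic acid (resolved enantiomer) | OC(=O)[C@H](c1cc(OCc2ccccc2)ccc1OC)[C@@H](c1cc(OCc2ccccc2)ccc1OC)C(O)=O
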